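**Retrosynthetic overview**

1. Target ⇐ hydrogenolysis of three benzyl ethers ⇐ aryl ketone made from an aryl bromide (Br–Li exchange, Weinreb amide). The bromide is a placeholder, so that the ring-forming step meets only one enolisable carbonyl group.
2. Key disconnection: the non-aromatic ring (numbered as 5-hydroxy-2,2,6,6-tetramethylcyclohex-4-ene-1,3-dione) is a cyclic tris-β-ketone. C1, C3 and C5 are carbonyl or enol carbons, C2 and C6 are quaternary CMe2 carbons, and C4, which carries the side chain, is the only enolisable α-carbon. Cutting C4–C5 and C1–C2 gives an acyclic isopropyl ketone (C2–C3–C4) and a 2,2-dimethylmalonyl unit (C5–C6–C1), joined in one flask by Claisen C-acylation and Dieckmann closure of a diketone dianion.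
3. The isopropyl ketone ⇐ bromination, oxidation and benzylation ⇐ isopropyl Grignard opening of a chroman-2-ol.
4. The stereocentre ⇐ iminium-catalysed asymmetric Friedel–Crafts alkylation of 2-methylphloroglucinol with (E)-5-methylhex-2-enal, itself from 3-methylbutanal.
5. Ring order: the aromatic ring is bought; a temporary lactol (pyran) ring is formed in step 2 and opened in step 3; the triketone ring is formed in step 7.

Key step: step 7

Remark: the lactol of step 2 is expected as a mixture of anomers, possibly with the isomeric lactol closed on the other ortho hydroxyl group; all open to the same aldehyde in step 3, so one form is drawn.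
Remark: the acid chloride ester used in step 7 (methyl 3-chloro-2,2-dimethyl-3-oxopropanoate) is taken to be a catalogue compound.

**Route**

Step 1
Reactants: 1 3-methylbutanal; 2 (triphenylphosphoranylidene)acetaldehyde
Product: 3 (2E)-5-methylhex-2-enal
Conditions: 1 (2 equiv), 2, toluene, 80 °C; distillation
Reagents that add atoms: none
Why: Wittig olefination with a stabilised formyl ylide should give the E-enal, and the excess of 1 limits a second homologation to the dienal.

Step 2
Reactants: 3 (2E)-5-methylhex-2-enal; 4 2-methylbenzene-1,3,5-triol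
Product: 6 (4R)-8-methyl-4-(2-methylpropyl)-3,4-dihydro-2H-chromene-2,5,7-triol, via open-chain aldehyde 5 (not isolated)
Conditions: 4 (3 equiv), (S)-2-[diphenyl(trimethylsilyloxy)methyl]pyrrolidine (20 mol %), PhCO2H (20 mol %), MeCN/CH2Cl2, 0 °C
Reagents that add atoms: none
Why: Iminium-catalysed asymmetric Friedel–Crafts alkylation followed by hemiacetalisation: the arene should add to the β-carbon of the E-iminium ion on the face away from the diphenyl(silyloxy)methyl group, which sets the R centre, the two free ring positions of 4 are equivalent, and the excess of 4 holds back a second alkylation.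

Step 3
Reactants: 6 (4R)-8-methyl-4-(2-methylpropyl)-3,4-dihydro-2H-chromene-2,5,7-triol; 7 isopropylmagnesium chloride
Product: 8 2-[(4R)-6-hydroxy-2,7-dimethyloctan-4-yl]-4-methylbenzene-1,3,5-triol
Conditions: i-PrMgCl (5 equiv), THF, −20 °C to rt; aq. NH4Cl
Reagents that add atoms: none
Why: Grignard addition to the aldehyde tautomer of the lactol, which opens as its magnesium phenoxide; three equivalents of 7 are used up by the hydroxyl groups, and the new carbinol centre, formed as both epimers, is removed in step 5.

Step 4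
Reactants: 8 2-[(4R)-6-hydroxy-2,7-dimethyloctan-4-yl]-4-methylbenzene-1,3,5-triol
Product: 9 (5R)-5-[2,4,6-tris(benzyloxy)-3-methylphenyl]-2,7-dimethyloctan-3-ol
Conditions: BnBr (3.6 equiv), K2CO3 (6 equiv), DMF, rt to 50 °C, under N2
Reagents that add atoms: benzyl bromide, BrCc1ccccc1
Why: Williamson etherification: K2CO3 forms only the three phenoxides, so the secondary alcohol should stay free, and the polar aprotic solvent favours O- over C-benzylation.

Step 5
Reactants: 9 (5R)-5-[2,4,6-tris(benzyloxy)-3-methylphenyl]-2,7-dimethyloctan-3-ol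
Product: 10 (5R)-5-[2,4,6-tris(benzyloxy)-3-methylphenyl]-2,7-dimethyloctan-3-one
Conditions: Dess–Martin periodinane (DMP), CH2Cl2, 0 °C to rt
Reagents that add atoms: none
Why: Dess–Martin oxidation of the secondary alcohol to the ketone under neutral conditions that should leave the benzyl ethers and the benzylic stereocentre untouched.

Step 6
Reactants: 10 (5R)-5-[2,4,6-tris(benzyloxy)-3-methylphenyl]-2,7-dimethyloctan-3-one
Product: 11 (5R)-5-[2,4,6-tris(benzyloxy)-3-bromo-5-methylphenyl]-2,7-dimethyloctan-3-one
Conditions: NBS (1.05 equiv), MeCN, 0 °C, dark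
Reagents that add atoms: N-bromosuccinimide, O=C1CCC(=O)N1Br
Why: Electrophilic aromatic bromination at the single free ring position, activated by three alkoxy groups, should be much faster than α-bromination of the ketone.

Step 7
Reactants: 11 (5R)-5-[2,4,6-tris(benzyloxy)-3-bromo-5-methylphenyl]-2,7-dimethyloctan-3-one; 12 methyl 3-chloro-2,2-dimethyl-3-oxopropanoate
Product: 14 4-{(1S)-1-[2,4,6-tris(benzyloxy)-3-bromo-5-methylphenyl]-3-methylbutyl}-5-hydroxy-2,2,6,6-tetramethylcyclohex-4-ene-1,3-dione, via diketo ester 13 (not isolated)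
Conditions: LiN(i-Pr)2 (2.1 equiv), THF, −78 °C; 12 (1.1 equiv), −78 °C; then LiN(i-Pr)2 (2.5 equiv), −78 to 0 °C; 1 M HCl
Reagents that add atoms: none
Why: Proposed new method: a one-flask [3+3] double Claisen annulation in which the kinetic lithium enolate of 11, formed at the methylene carbon next to the stereocentre, is C-acylated by the acid chloride end of 12 to give 13 as its lithium diketonate (bond C4–C5), and a second deprotonation at the only remaining acidic C–H, the isopropyl methine, gives a 1,3-diketone dianion whose tertiary carbanion attacks the methyl ester and expels methoxide (bond C1–C2). The closest known reaction types are the C-acylation of ketone lithium enolates by acid chlorides, the acylation of 1,3-diketone dianions at the terminal carbon by esters, Dieckmann closures that give cyclohexane-1,3,5-triones and, for the overall α,α′-annulation of a ketone by a malonyl unit, the Effenberger cyclisation. The carbocycle closes by a 6-(enolendo)-exo-trig Dieckmann-type attack, helped by the two gem-dimethyl groups (Thorpe–Ingold effect) and made irreversible because the product leaves as the enolate of a vinylogous acid. No stereocentre is formed, and the existing benzylic centre has no acidic hydrogen and no leaving group (all phenols are benzylated, so no quinone methide or retro-Michael path is open), so it should be untouched. The step needs C- over O-acylation and reaction at the hindered methine: the malonyl unit has no α-hydrogen and so can form neither a ketene nor an enolate, O-acylation of the diketonate by the methyl ester is reversible, the aryl bromide stands in for the later aryl ketone so that 11 holds a single enolisable carbonyl group, and a minor first acylation at the methine would converge on the same ring by Dieckmann closure at the methylene carbon.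

Step 8
Reactants: 14 4-{(1S)-1-[2,4,6-tris(benzyloxy)-3-bromo-5-methylphenyl]-3-methylbutyl}-5-hydroxy-2,2,6,6-tetramethylcyclohex-4-ene-1,3-dione; 15 N-methoxy-N-methyl-3-phenylpropanamide
Product: 17 4-{(1S)-1-[2,4,6-tris(benzyloxy)-3-methyl-5-(3-phenylpropanoyl)phenyl]-3-methylbutyl}-5-hydroxy-2,2,6,6-tetramethylcyclohex-4-ene-1,3-dione, via aryllithium 16 (not isolated)
Conditions: NaH (1.1 equiv), THF, 0 °C; t-BuLi (2.2 equiv), −78 °C; then 15 (1.5 equiv), −78 to 0 °C; aq. NH4Cl
Reagents that add atoms: none
Why: After the acidic enol is masked as its sodium enolate, bromine–lithium exchange and acylation of the aryllithium by the Weinreb amide (Weinreb ketone synthesis) should give the aryl ketone without over-addition, and the hindered non-enolisable ring ketone between the two quaternary carbons is expected to survive at −78 °C.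

Step 9
Reactants: 17 4-{(1S)-1-[2,4,6-tris(benzyloxy)-3-methyl-5-(3-phenylpropanoyl)phenyl]-3-methylbutyl}-5-hydroxy-2,2,6,6-tetramethylcyclohex-4-ene-1,3-dione
Product: 18 5-hydroxy-2,2,6,6-tetramethyl-4-{(1S)-3-methyl-1-[2,4,6-trihydroxy-3-methyl-5-(3-phenylpropanoyl)phenyl]butyl}cyclohex-4-ene-1,3-dione
Conditions: H2 (1 atm), 10% Pd/C, EtOAc/MeOH, rt
Reagents that add atoms: none
Why: Hydrogenolysis of the three benzyl ethers over Pd/C frees the phenols under neutral conditions, so neither acid-induced cyclodehydration to a xanthene nor base-induced retro-Michael racemisation of the benzylic centre should occur.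

**Compound list**

1 | 3-methylbutanal | CC(C)CC=O | starting material
2 | (triphenylphosphoranylidene)acetaldehyde | O=CC=P(c1ccccc1)(c1ccccc1)c1ccccc1 | starting material
3 | (2E)-5-methylhex-2-enal | CC(C)C/C=C/C=O | intermediate
4 | 2-methylbenzene-1,3,5-triol | Cc1c(O)cc(O)cc1O | starting material
5 | (3R)-5-methyl-3-(2,4,6-trihydroxy-3-methylphenyl)hexanal | Cc1c(O)cc(O)c([C@H](CC(C)C)CC=O)c1O | intermediate
6 | (4R)-8-methyl-4-(2-methylpropyl)-3,4-dihydro-2H-chromene-2,5,7-triol (anomers) | Cc1c(O)cc(O)c2[C@H](CC(C)C)CC(O)Oc12 | intermediate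
7 | isopropylmagnesium chloride | CC(C)[Mg]Cl | starting material
8 | 2-[(4R)-6-hydroxy-2,7-dimethyloctan-4-yl]-4-methylbenzene-1,3,5-triol (carbinol epimers) | Cc1c(O)cc(O)c([C@H](CC(C)C)CC(O)C(C)C)c1O | intermediate
9 | (5R)-5-[2,4,6-tris(benzyloxy)-3-methylphenyl]-2,7-dimethyloctan-3-ol (carbinol epimers) | Cc1c(OCc2ccccc2)cc(OCc2ccccc2)c([C@H](CC(C)C)CC(O)C(C)C)c1OCc1ccccc1 | intermediate
10 | (5R)-5-[2,4,6-tris(benzyloxy)-3-methylphenyl]-2,7-dimethyloctan-3-one | Cc1c(OCc2ccccc2)cc(OCc2ccccc2)c([C@H](CC(C)C)CC(=O)C(C)C)c1OCc1ccccc1 | intermediate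
11 | (5R)-5-[2,4,6-tris(benzyloxy)-3-bromo-5-methylphenyl]-2,7-dimethyloctan-3-one | Cc1c(OCc2ccccc2)c(Br)c(OCc2ccccc2)c([C@H](CC(C)C)CC(=O)C(C)C)c1OCc1ccccc1 | intermediate
12 | methyl 3-chloro-2,2-dimethyl-3-oxopropanoate | COC(=O)C(C)(C)C(Cl)=O | starting material
13 | methyl 4-{(1R)-1-[2,4,6-tris(benzyloxy)-3-bromo-5-methylphenyl]-3-methylbutyl}-2,2,6-trimethyl-3,5-dioxoheptanoate (present as its lithium diketonate) | Cc1c(OCc2ccccc2)c(Br)c(OCc2ccccc2)c([C@H](CC(C)C)C(C(=O)C(C)C)C(=O)C(C)(C)C(=O)OC)c1OCc1ccccc1 | intermediate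
14 | 4-{(1S)-1-[2,4,6-tris(benzyloxy)-3-bromo-5-methylphenyl]-3-methylbutyl}-5-hydroxy-2,2,6,6-tetramethylcyclohex-4-ene-1,3-dione | Cc1c(OCc2ccccc2)c(Br)c(OCc2ccccc2)c([C@H](CC(C)C)C2=C(O)C(C)(C)C(=O)C(C)(C)C2=O)c1OCc1ccccc1 | intermediate
15 | N-methoxy-N-methyl-3-phenylpropanamide | CON(C)C(=O)CCc1ccccc1 | starting material
16 | aryllithium formed from the sodium enolate of 14 by bromine–lithium exchange | [Li]c1c(OCc2ccccc2)c(C)c(OCc2ccccc2)c([C@H](CC(C)C)C2=C(O[Na])C(C)(C)C(=O)C(C)(C)C2=O)c1OCc1ccccc1 | intermediate
17 | 4-{(1S)-1-[2,4,6-tris(benzyloxy)-3-methyl-5-(3-phenylpropanoyl)phenyl]-3-methylbutyl}-5-hydroxy-2,2,6,6-tetramethylcyclohex-4-ene-1,3-dione | Cc1c(OCc2ccccc2)c(C(=O)CCc2ccccc2)c(OCc2ccccc2)c([C@H](CC(C)C)C2=C(O)C(C)(C)C(=O)C(C)(C)C2=O)c1OCc1ccccc1 | intermediate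
18 | 5-hydroxy-2,2,6,6-tetramethyl-4-{(1S)-3-methyl-1-[2,4,6-trihydroxy-3-methyl-5-(3-phenylpropanoyl)phenyl]butyl}cyclohex-4-ene-1,3-dione (CNP0188786.1) | Cc1c(O)c(C(=O)CCc2ccccc2)c(O)c([C@H](CC(C)C)C2=C(O)C(C)(C)C(=O)C(C)(C)C2=O)c1O | target

**Step count and risks**

Total step count: 9. Longest linear sequence: 9 steps (1 to 18).

Steps most likely to fail:

1. Step 7 (proposed new method). What may go wrong: O-acylation of the enolate instead of C-acylation, or no deprotonation at the hindered isopropyl methine, so that the sequence stops at the open-chain diketonate. Fallback with known chemistry: the triketone ring is not built but bought, and the benzylic bond is made last. It sets out from 1 and 4 and comes back at 18. Commercial 2,2,4,4-tetramethylcyclohexane-1,3,5-trione F1 is condensed with 1 (Knoevenagel, piperidine) to 2,2,4,4-tetramethyl-6-(3-methylbutylidene)cyclohexane-1,3,5-trione F2. Compound 4 is acylated with 3-phenylpropanoyl chloride and AlCl3 (Friedel–Crafts) to 1-(2,4,6-trihydroxy-3-methylphenyl)-3-phenylpropan-1-one F3. The Friedel–Crafts-type Michael addition of F3 to F2, a known construction for this compound family, is run under a chiral Lewis acid such as LiAl(BINOL)2, with the BINOL enantiomer chosen for the S adduct, and should give 18 directly.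

2. Step 8. What may go wrong: addition of t-BuLi to the ring ketone, or proton transfer from the Weinreb amide to the hindered aryllithium, which would return the debrominated arene. Fallback: electrophilic instead of organolithium acylation. It sets out from 14 and comes back at 18. Hydrogenolysis with hydrodebromination (H2, Pd/C, Et3N) should give 5-hydroxy-2,2,6,6-tetramethyl-4-[(1S)-3-methyl-1-(2,4,6-trihydroxy-3-methylphenyl)butyl]cyclohex-4-ene-1,3-dione F4. Friedel–Crafts acylation of its single free ring position with 3-phenylpropanoyl chloride and TiCl4 in CH2Cl2 at low temperature, to limit acid-induced cyclodehydration and loss of configuration, should give 18.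

3. Step 2. What may go wrong: a second alkylation at the other free ring position, and erosion of enantioselectivity by an uncatalysed background addition of the very nucleophilic triol. Fallback: auxiliary-controlled conjugate addition of a monofunctional aryl nucleophile. It sets out from 4 and 1 and comes back at 10.
   - Compound 4 is benzylated (BnBr, K2CO3, DMF) to 1,3,5-tris(benzyloxy)-2-methylbenzene F5 and monobrominated (NBS) to 1,3,5-tris(benzyloxy)-2-bromo-4-methylbenzene F6.
   - Compound 1 is condensed with malonic acid (pyridine, piperidine, Doebner variant of the Knoevenagel reaction) to (2E)-5-methylhex-2-enoic acid F7. Through its pivaloyl mixed anhydride, F7 acylates lithiated (S)-4-phenyl-1,3-oxazolidin-2-one to give (4S)-3-[(2E)-5-methylhex-2-enoyl]-4-phenyl-1,3-oxazolidin-2-one F8.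
   - The Grignard reagent of F6 with CuBr·SMe2 is expected to add to the magnesium-chelated imide anti to its phenyl group, giving (4S)-3-{(3R)-3-[2,4,6-tris(benzyloxy)-3-methylphenyl]-5-methylhexanoyl}-4-phenyl-1,3-oxazolidin-2-one F9.
   - Transamidation with MeNH(OMe)·HCl and AlMe3 gives (3R)-3-[2,4,6-tris(benzyloxy)-3-methylphenyl]-N-methoxy-N,5-dimethylhexanamide F10, and 7 converts it to 10.

Further compounds
F1 | step 7 | 2,2,4,4-tetramethylcyclohexane-1,3,5-trione (commercial) | CC1(C)C(=O)CC(=O)C(C)(C)C1=O
F2 | step 7 | 2,2,4,4-tetramethyl-6-(3-methylbutylidene)cyclohexane-1,3,5-trione | CC(C)CC=C1C(=O)C(C)(C)C(=O)C(C)(C)C1=O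
F3 | step 7 | 1-(2,4,6-trihydroxy-3-methylphenyl)-3-phenylpropan-1-one | Cc1c(O)cc(O)c(C(=O)CCc2ccccc2)c1O
F4 | step 8 | 5-hydroxy-2,2,6,6-tetramethyl-4-[(1S)-3-methyl-1-(2,4,6-trihydroxy-3-methylphenyl)butyl]cyclohex-4-ene-1,3-dione | Cc1c(O)cc(O)c([C@H](CC(C)C)C2=C(O)C(C)(C)C(=O)C(C)(C)C2=O)c1O
F5 | step 2 | 1,3,5-tris(benzyloxy)-2-methylbenzene | Cc1c(OCc2ccccc2)cc(OCc2ccccc2)cc1OCc1ccccc1
F6 | step 2 | 1,3,5-tris(benzyloxy)-2-bromo-4-methylbenzene | Cc1c(OCc2ccccc2)cc(OCc2ccccc2)c(Br)c1OCc1ccccc1
F7 | step 2 | (2E)-5-methylhex-2-enoic acid | CC(C)C/C=C/C(O)=O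
F8 | step 2 | (4S)-3-[(2E)-5-methylhex-2-enoyl]-4-phenyl-1,3-oxazolidin-2-one | CC(C)C/C=C/C(=O)N1[C@@H](c2ccccc2)COC1=O
F9 | step 2 | (4S)-3-{(3R)-3-[2,4,6-tris(benzyloxy)-3-methylphenyl]-5-methylhexanoyl}-4-phenyl-1,3-oxazolidin-2-one | Cc1c(OCc2ccccc2)cc(OCc2ccccc2)c([C@H](CC(C)C)CC(=O)N2[C@@H](c3ccccc3)COC2=O)c1OCc1ccccc1
F10 | step 2 | (3R)-3-[2,4,6-tris(benzyloxy)-3-methylphenyl]-N-methoxy-N,5-dimethylhexanamide | Cc1c(OCc2ccccc2)cc(OCc2ccccc2)c([C@H](CC(C)C)CC(=O)N(C)OC)c1OCc1ccccc1
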